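**Retrosynthetic overview**

- Numbering (3,7-dioxabicyclo[3.3.0]octane): C1 = acetoxylated bridgehead, C2 = guaiacyl carbon, O3, C4H2, C5 = bridgehead CH, C6 = veratryl carbon, O7, C8H2. Ring A = C1–C2–O3–C4–C5; ring B = C5–C6–O7–C8–C1.
- Endgame: the target comes from the bridgehead tertiary alcohol by O-acetylation at C1 and release of the phenol.
- Key disconnection: C1–C2, the bond between the fully substituted carbinol bridgehead and the benzylic guaiacyl carbon. A Norrish–Yang photocyclization (1,6-hydrogen transfer from the vanillyl ether CH2 to the excited C1 ketone) of a monocyclic 5-aryl-4-(aryl-methoxymethyl)dihydrofuran-3-one closes ring A and sets C1 and C2 together, relayed from C5/C6.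
- Ring B is formed first: the furanone comes from an anti homoallylic alcohol by epoxidation/5-endo etherification (O7–C8) and oxidation at C1.
- The homoallylic alcohol comes from veratraldehyde by a catalytic enantioselective anti-(hydroxymethyl)allylation (C5–C6 bond, the only absolute stereocontrol in the route) and primary O-alkylation with a protected vanillyl bromide.

Key step: step 6

Remark (assumption): the sense of induction in step 1 is assigned by analogy. The ligand antipode wanted is the one that sends the allyl unit to the si face of the aldehyde; it is written as (S)-SEGPHOS and would be exchanged for (R)-SEGPHOS if the sense is the opposite.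

**Route**

Step 1
Reactants: 1 3,4-dimethoxybenzaldehyde; 2 4-vinyl-1,3-dioxolan-2-one (racemic)
Product: 3 (1S,2R)-1-(3,4-dimethoxyphenyl)-2-vinylpropane-1,3-diol (anti)
Conditions: [Ir(cod)Cl]2 (2.5 mol %), (S)-SEGPHOS (5 mol %), 4-cyano-3-nitrobenzoic acid (10 mol %), K3PO4 (cat.), i-PrOH (2 equiv), THF, 70 °C
Reagents that add atoms: none
Why: Iridium-catalysed transfer-hydrogenative carbonyl (hydroxymethyl)allylation: ionization and decarboxylation of the allylic carbonate give an (E)-configured (hydroxymethyl)allyl-iridium species that should add through a closed chair transition state, which sets C5 anti to the new carbinol, while the chiral bisphosphine complex selects the si face of the aldehyde (C6 = S).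

Step 2
Reactants: 4 [4-(benzyloxy)-3-methoxyphenyl]methanol
Product: 5 4-(benzyloxy)-3-methoxybenzyl bromide
Conditions: PBr3 (0.4 equiv), Et2O, 0 °C; used freshly prepared
Reagents that add atoms: phosphorus tribromide, BrP(Br)Br
Why: Standard conversion of a benzylic alcohol into the bromide by PBr3 (substitution of the phosphite ester by bromide); no stereocentre is involved.

Step 3
Reactants: 3 (1S,2R)-1-(3,4-dimethoxyphenyl)-2-vinylpropane-1,3-diol; 5 4-(benzyloxy)-3-methoxybenzyl bromide
Product: 7 (1S,2R)-2-({[4-(benzyloxy)-3-methoxyphenyl]methoxy}methyl)-1-(3,4-dimethoxyphenyl)but-3-en-1-ol, via dibutylstannylene acetal 6 (not isolated)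
Conditions: Bu2SnO (1.05 equiv), toluene, reflux (Dean–Stark); then 5, Bu4NI (cat.), toluene, 70 °C
Reagents that add atoms: none
Why: Stannylene-acetal-mediated regioselective O-alkylation: in the six-membered dioxastanninane the primary oxygen is the more nucleophilic site, so the reactive benzylic bromide should alkylate O3 and leave the benzylic secondary hydroxyl free; both stereocentres are untouched.

Step 4
Reactants: 7 (1S,2R)-2-({[4-(benzyloxy)-3-methoxyphenyl]methoxy}methyl)-1-(3,4-dimethoxyphenyl)but-3-en-1-ol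
Product: 9 (4S,5S)-4-({[4-(benzyloxy)-3-methoxyphenyl]methoxy}methyl)-5-(3,4-dimethoxyphenyl)oxolan-3-ol (both C3 epimers), via terminal epoxide 8 (not isolated)
Conditions: mCPBA (1.3 equiv), CH2Cl2, 0 °C → rt; then PPTS (10 mol %), rt
Reagents that add atoms: meta-chloroperoxybenzoic acid, OOC(=O)c1cccc(Cl)c1
Why: Prilezhaev epoxidation of the terminal alkene followed by acid-catalysed 5-endo opening of the epoxide at its CH2 terminus by the benzylic hydroxyl (the known isomerization of 3,4-epoxy alcohols to oxolan-3-ols; the 4-exo mode to an oxetane is disfavoured by strain) closes ring B; the new carbinol centre is removed in step 5, so both epoxide epimers converge, and C5/C6 are not touched.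

Step 5
Reactants: 9 (4S,5S)-4-({[4-(benzyloxy)-3-methoxyphenyl]methoxy}methyl)-5-(3,4-dimethoxyphenyl)oxolan-3-ol
Product: 10 (4R,5S)-4-({[4-(benzyloxy)-3-methoxyphenyl]methoxy}methyl)-5-(3,4-dimethoxyphenyl)dihydrofuran-3(2H)-one (trans)
Conditions: Dess–Martin periodinane (1.3 equiv), NaHCO3, CH2Cl2, 0 °C → rt
Reagents that add atoms: none
Why: Dess–Martin oxidation under buffered, base-free conditions should give the β-alkoxy ketone without β-elimination; the 4,5-trans arrangement delivered by the anti diol is also the thermodynamic one, so the centre α to the ketone is not at risk.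

Step 6
Reactants: 10 (4R,5S)-4-({[4-(benzyloxy)-3-methoxyphenyl]methoxy}methyl)-5-(3,4-dimethoxyphenyl)dihydrofuran-3(2H)-one
Product: 12 (1S,2R,5R,6S)-2-[4-(benzyloxy)-3-methoxyphenyl]-6-(3,4-dimethoxyphenyl)-3,7-dioxabicyclo[3.3.0]octan-1-ol, via 1,5-biradical 11 (not isolated)
Conditions: hν (medium-pressure Hg lamp, Pyrex filter, λ > 290 nm), degassed benzene (0.005 M), rt
Reagents that add atoms: none
Why: n→π* excitation of the furanone carbonyl gives an oxygen-centred excited state that abstracts a hydrogen from the benzylic ether carbon C2 through a seven-membered transition state (1,6-hydrogen transfer, a formal δ-abstraction because the γ-position is the ether oxygen O3), and the 1,5-biradical 11 collapses by radical–radical coupling to the C1–C2 bond (Norrish–Yang cyclization). The closest known reaction type is the δ-hydrogen abstraction/Yang cyclization of β-alkoxy ketones to 3-hydroxytetrahydrofurans, including 4-(benzyloxymethyl)dihydrofuran-3-ones. Ring A (C1–C2–O3–C4–C5) is closed by five-membered radical recombination and can only be cis-fused, because the O3–C4 tether holds C2 on the face of ring B that carries C4; this places the new hydroxyl cis to H-5 (C1 = S, relayed from C5). C2 is set in the same event: the planar benzylic radical should couple with its aryl group turned to the convex face, away from C8H2 and the concave pocket of the forming bicycle (aryl cis to OH, C2 = R). The step needs site selectivity in the hydrogen transfer, which the substrate secures because the only other activated C–H (C6–H) lies in the ring and cannot reach the carbonyl oxygen, and it needs cyclization to outrun α-cleavage, which the weak, doubly activated (benzylic and α-oxy) C2–H bond favours. Pyrex-filtered light, high dilution and exclusion of oxygen limit direct excitation of the aryl ethers and bimolecular quenching.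

Step 7
Reactants: 12 (1S,2R,5R,6S)-2-[4-(benzyloxy)-3-methoxyphenyl]-6-(3,4-dimethoxyphenyl)-3,7-dioxabicyclo[3.3.0]octan-1-ol
Product: 13 (1S,2R,5R,6S)-2-[4-(benzyloxy)-3-methoxyphenyl]-6-(3,4-dimethoxyphenyl)-3,7-dioxabicyclo[3.3.0]octan-1-yl acetate
Conditions: Ac2O (5 equiv), DMAP (1 equiv), Et3N, CH2Cl2, 40 °C
Reagents that add atoms: acetic anhydride, CC(=O)OC(C)=O
Why: DMAP-catalysed (Steglich-type) acylation should esterify the hindered tertiary bridgehead alcohol under non-acidic conditions that do not ionize the benzylic ethers; O-acylation leaves all four stereocentres unchanged.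

Step 8
Reactants: 13 (1S,2R,5R,6S)-2-[4-(benzyloxy)-3-methoxyphenyl]-6-(3,4-dimethoxyphenyl)-3,7-dioxabicyclo[3.3.0]octan-1-yl acetate
Product: 14 (1S,2R,5R,6S)-6-(3,4-dimethoxyphenyl)-2-(4-hydroxy-3-methoxyphenyl)-3,7-dioxabicyclo[3.3.0]octan-1-yl acetate (target)
Conditions: H2 (1 atm), 10% Pd/C, EtOAc, rt, stopped at full conversion of 13
Reagents that add atoms: none
Why: Catalytic hydrogenolysis should cleave the aryl benzyl ether faster than the dialkyl benzylic C–O bonds of the furofuran, and the tertiary acetate is inert, so the phenol is released without change at any stereocentre.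

**Compound list**

1 | 3,4-dimethoxybenzaldehyde (veratraldehyde) | COc1ccc(C=O)cc1OC | starting material
2 | 4-vinyl-1,3-dioxolan-2-one (vinyl ethylene carbonate, racemic) | C=CC1COC(=O)O1 | starting material
3 | (1S,2R)-1-(3,4-dimethoxyphenyl)-2-vinylpropane-1,3-diol | COc1ccc(cc1OC)[C@@H](O)[C@@H](CO)C=C | intermediate
4 | [4-(benzyloxy)-3-methoxyphenyl]methanol | OCc1ccc(OCc2ccccc2)c(OC)c1 | starting material
5 | 4-(benzyloxy)-3-methoxybenzyl bromide | BrCc1ccc(OCc2ccccc2)c(OC)c1 | intermediate
6 | (4S,5R)-2,2-dibutyl-4-(3,4-dimethoxyphenyl)-5-vinyl-1,3,2-dioxastanninane (stannylene acetal) | COc1ccc(cc1OC)[C@H]1O[Sn](CCCC)(CCCC)OC[C@H]1C=C | intermediate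
7 | (1S,2R)-2-({[4-(benzyloxy)-3-methoxyphenyl]methoxy}methyl)-1-(3,4-dimethoxyphenyl)but-3-en-1-ol | COc1ccc(cc1OC)[C@@H](O)[C@@H](COCc1ccc(OCc2ccccc2)c(OC)c1)C=C | intermediate
8 | (1S,2R)-3-{[4-(benzyloxy)-3-methoxyphenyl]methoxy}-1-(3,4-dimethoxyphenyl)-2-(oxiran-2-yl)propan-1-ol (both oxirane epimers) | COc1ccc(cc1OC)[C@@H](O)[C@@H](COCc1ccc(OCc2ccccc2)c(OC)c1)C1CO1 | intermediate
9 | (4S,5S)-4-({[4-(benzyloxy)-3-methoxyphenyl]methoxy}methyl)-5-(3,4-dimethoxyphenyl)oxolan-3-ol (both C3 epimers) | COc1ccc(cc1OC)[C@H]1OCC(O)[C@@H]1COCc1ccc(OCc2ccccc2)c(OC)c1 | intermediate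
10 | (4R,5S)-4-({[4-(benzyloxy)-3-methoxyphenyl]methoxy}methyl)-5-(3,4-dimethoxyphenyl)dihydrofuran-3(2H)-one | COc1ccc(cc1OC)[C@H]1OCC(=O)[C@@H]1COCc1ccc(OCc2ccccc2)c(OC)c1 | intermediate
11 | 1,5-biradical of 10 (hydroxy-substituted C1 radical and benzylic C2 radical) | COc1ccc(cc1OC)[C@H]1OC[C](O)[C@@H]1CO[CH]c1ccc(OCc2ccccc2)c(OC)c1 | intermediate
12 | (1S,2R,5R,6S)-2-[4-(benzyloxy)-3-methoxyphenyl]-6-(3,4-dimethoxyphenyl)-3,7-dioxabicyclo[3.3.0]octan-1-ol | COc1cc([C@H]2OC[C@@H]3[C@@H](c4ccc(OC)c(OC)c4)OC[C@]23O)ccc1OCc1ccccc1 | intermediate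
13 | (1S,2R,5R,6S)-2-[4-(benzyloxy)-3-methoxyphenyl]-6-(3,4-dimethoxyphenyl)-3,7-dioxabicyclo[3.3.0]octan-1-yl acetate | COc1cc([C@H]2OC[C@@H]3[C@@H](c4ccc(OC)c(OC)c4)OC[C@]23OC(C)=O)ccc1OCc1ccccc1 | intermediate
14 | (1S,2R,5R,6S)-6-(3,4-dimethoxyphenyl)-2-(4-hydroxy-3-methoxyphenyl)-3,7-dioxabicyclo[3.3.0]octan-1-yl acetate | COc1cc([C@H]2OC[C@@H]3[C@@H](c4ccc(OC)c(OC)c4)OC[C@]23OC(C)=O)ccc1O | target

**Step count and risks**

Total step count: 8. Longest linear sequence: 7 (steps 1, 3, 4, 5, 6, 7, 8); step 2 is a one-step branch.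

Steps most likely to fail:

1. Step 6 (key photocyclization). The excited ketone may fragment by α-cleavage or return the hydrogen instead of coupling, and the biradical may couple on the concave face and give the C2 epimer. The fallback sets out from diol 3 and comes back at 12; it forms the C2–O3 bond last instead of the C1–C2 bond.
   - Selective silylation of the primary hydroxyl (TBSCl, imidazole, CH2Cl2, 0 °C) should give (1S,2R)-2-{[(tert-butyldimethylsilyl)oxy]methyl}-1-(3,4-dimethoxyphenyl)but-3-en-1-ol F1.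
   - Epoxidation/cyclization as in step 4 should give (4S,5S)-4-{[(tert-butyldimethylsilyl)oxy]methyl}-5-(3,4-dimethoxyphenyl)oxolan-3-ol F2, and Dess–Martin oxidation the ketone (4R,5S)-4-{[(tert-butyldimethylsilyl)oxy]methyl}-5-(3,4-dimethoxyphenyl)dihydrofuran-3(2H)-one F3.
   - Bromide 5 and PPh3 (toluene, 80 °C) give {[4-(benzyloxy)-3-methoxyphenyl]methyl}triphenylphosphonium bromide F4. Its ylide (KHMDS, THF, −78 °C) should convert F3 by Wittig olefination into (2S,3R)-4-{[4-(benzyloxy)-3-methoxyphenyl]methylidene}-3-{[(tert-butyldimethylsilyl)oxy]methyl}-2-(3,4-dimethoxyphenyl)oxolane F5 (E/Z mixture).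
   - Upjohn dihydroxylation (OsO4 cat., NMO) on the face anti to the CH2OTBS group should give (3S,4R,5S)-3-{[4-(benzyloxy)-3-methoxyphenyl](hydroxy)methyl}-4-{[(tert-butyldimethylsilyl)oxy]methyl}-5-(3,4-dimethoxyphenyl)oxolan-3-ol F6, with the tertiary hydroxyl cis to H-5.
   - TBAF should give (3S,4R,5S)-3-{[4-(benzyloxy)-3-methoxyphenyl](hydroxy)methyl}-5-(3,4-dimethoxyphenyl)-4-(hydroxymethyl)oxolan-3-ol F7. CSA (cat., CH2Cl2) should then ionize the p-alkoxybenzylic carbinol; capture of the cation by the primary hydroxyl closes ring A with the aryl group on the convex face and gives 12.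

2. Step 4 (epoxidation/5-endo etherification). The ether oxygen O3 may open the epoxide in place of the hydroxyl and lose its benzylic group, or the electron-rich benzylic alcohol may ionize under acid. The fallback sets out from 7 and comes back at 9; it replaces epoxide opening by displacement of a sulfonate under non-acidic conditions.
   - Upjohn dihydroxylation of 7 should give (3R,4S)-3-({[4-(benzyloxy)-3-methoxyphenyl]methoxy}methyl)-4-(3,4-dimethoxyphenyl)butane-1,2,4-triol F8 (both C2 epimers).
   - Selective sulfonylation of the primary hydroxyl (TsCl, Et3N, Bu2SnO cat., CH2Cl2) should give (3R,4S)-3-({[4-(benzyloxy)-3-methoxyphenyl]methoxy}methyl)-4-(3,4-dimethoxyphenyl)-2,4-dihydroxybutyl 4-methylbenzenesulfonate F9. On warming in pyridine it should be displaced by the benzylic hydroxyl (5-exo-tet cyclization) to give 9.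

3. Step 1 (catalytic hydroxymethylallylation). Enantio- or anti-selectivity may be insufficient with this carbonate donor, or transfer hydrogenation may reduce the electron-rich aldehyde faster than it couples. The fallback sets out from bromide 5 (with aldehyde 1) and comes back at 7, so it also bypasses 3 and step 3; stereocontrol comes from a stoichiometric chiral borane.
   - Alkylation of buta-2,3-dien-1-ol with 5 (NaH, THF, 0 °C) should give 1-(benzyloxy)-4-[(buta-2,3-dien-1-yloxy)methyl]-2-methoxybenzene F10.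
   - Hydroboration of the terminal double bond with (−)-diisopinocampheylborane (from (+)-α-pinene) and equilibration to the (E)-allylborane should give [(2E)-4-{[4-(benzyloxy)-3-methoxyphenyl]methoxy}but-2-en-1-yl]bis(isopinocampheyl)borane F11, which is not isolated.
   - Addition of aldehyde 1 at −78 °C (Brown allylboration, chair transition state, si-face attack expected by analogy with aromatic aldehydes) and oxidative work-up (NaOH, H2O2) should give the anti adduct 7.

**Further compounds**

F1 | step 6 | (1S,2R)-2-{[(tert-butyldimethylsilyl)oxy]methyl}-1-(3,4-dimethoxyphenyl)but-3-en-1-ol | COc1ccc(cc1OC)[C@@H](O)[C@@H](CO[Si](C)(C)C(C)(C)C)C=C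
F2 | step 6 | (4S,5S)-4-{[(tert-butyldimethylsilyl)oxy]methyl}-5-(3,4-dimethoxyphenyl)oxolan-3-ol (both C3 epimers) | COc1ccc(cc1OC)[C@H]1OCC(O)[C@@H]1CO[Si](C)(C)C(C)(C)C
F3 | step 6 | (4R,5S)-4-{[(tert-butyldimethylsilyl)oxy]methyl}-5-(3,4-dimethoxyphenyl)dihydrofuran-3(2H)-one | COc1ccc(cc1OC)[C@H]1OCC(=O)[C@@H]1CO[Si](C)(C)C(C)(C)C
F4 | step 6 | {[4-(benzyloxy)-3-methoxyphenyl]methyl}triphenylphosphonium bromide | [Br-].COc1cc(C[P+](c2ccccc2)(c2ccccc2)c2ccccc2)ccc1OCc1ccccc1
F5 | step 6 | (2S,3R)-4-{[4-(benzyloxy)-3-methoxyphenyl]methylidene}-3-{[(tert-butyldimethylsilyl)oxy]methyl}-2-(3,4-dimethoxyphenyl)oxolane (E/Z mixture) | COc1ccc(cc1OC)[C@H]1OCC(=Cc2ccc(OCc3ccccc3)c(OC)c2)[C@@H]1CO[Si](C)(C)C(C)(C)C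
F6 | step 6 | (3S,4R,5S)-3-{[4-(benzyloxy)-3-methoxyphenyl](hydroxy)methyl}-4-{[(tert-butyldimethylsilyl)oxy]methyl}-5-(3,4-dimethoxyphenyl)oxolan-3-ol (epimers at the exocyclic carbinol) | COc1ccc(cc1OC)[C@H]1OC[C@](O)(C(O)c2ccc(OCc3ccccc3)c(OC)c2)[C@@H]1CO[Si](C)(C)C(C)(C)C
F7 | step 6 | (3S,4R,5S)-3-{[4-(benzyloxy)-3-methoxyphenyl](hydroxy)methyl}-5-(3,4-dimethoxyphenyl)-4-(hydroxymethyl)oxolan-3-ol (epimers at the exocyclic carbinol) | COc1ccc(cc1OC)[C@H]1OC[C@](O)(C(O)c2ccc(OCc3ccccc3)c(OC)c2)[C@@H]1CO
F8 | step 4 | (3R,4S)-3-({[4-(benzyloxy)-3-methoxyphenyl]methoxy}methyl)-4-(3,4-dimethoxyphenyl)butane-1,2,4-triol (both C2 epimers) | COc1ccc(cc1OC)[C@@H](O)[C@@H](COCc1ccc(OCc2ccccc2)c(OC)c1)C(O)CO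
F9 | step 4 | (3R,4S)-3-({[4-(benzyloxy)-3-methoxyphenyl]methoxy}methyl)-4-(3,4-dimethoxyphenyl)-2,4-dihydroxybutyl 4-methylbenzenesulfonate (both C2 epimers) | COc1ccc(cc1OC)[C@@H](O)[C@@H](COCc1ccc(OCc2ccccc2)c(OC)c1)C(O)COS(=O)(=O)c1ccc(C)cc1
F10 | step 1 | 1-(benzyloxy)-4-[(buta-2,3-dien-1-yloxy)methyl]-2-methoxybenzene | C=C=CCOCc1ccc(OCc2ccccc2)c(OC)c1
F11 | step 1 | [(2E)-4-{[4-(benzyloxy)-3-methoxyphenyl]methoxy}but-2-en-1-yl]bis(isopinocampheyl)borane, isopinocampheyl groups from (+)-α-pinene | C[C@H]1[C@@H](C[C@@H]2C[C@H]1C2(C)C)B(C/C=C/COCc1ccc(OCc2ccccc2)c(OC)c1)[C@@H]1C[C@@H]2C[C@H]([C@H]1C)C2(C)C
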